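**Retrosynthetic overview**

1. The target (3R,4R)-lactone is traced back through hydrogenolysis of two aryl benzyl ethers, epimerisation at C3 of the cis-lactone, and face-selective hydrogenation of the C3=C4 butenolide.
2. The plan rests on one feature: ring A (O1–C2(=O)–C3–C4–C5) carries a vanillyl arm on C3 and an isovanillyl arm on C4. These differ only in which remote oxygen is OH and which is OMe, so no reagent can tell them apart. The position of C2=O next to C3 must therefore follow from the order of bond formation.
3. Key disconnection: the butenolide is cut at C4–CH2(isovanillyl), C2–C3 and C2–O1. The pieces are a 4-arylbut-2-yn-1-ol (vanillyl arm plus C3, C4, C5, O1), a benzylic Grignard reagent (isovanillyl arm) and CO2 (C2). Ring A is the only ring formed and closes in this step.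
4. The alkynol comes from O-benzylvanillin and propargyl alcohol; the Grignard reagent comes from O-benzylisovanillin.

Key step: step 7

Assumption: which antipode of the ferrocenyl ligand delivers the (4R) lactone in step 8 cannot be derived reliably from models. It is to be fixed in a first small run, with the absolute configuration secured by anomalous-dispersion X-ray analysis of a crystalline derivative. The route is written with the ZhaoPhos enantiomer that gives (4R).

Remark: both O-benzyl aldehydes are commercial; each is also one step from vanillin or isovanillin (BnBr, K2CO3).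

**Route**

Step 1
Reactants: 1 4-benzyloxy-3-methoxybenzaldehyde (O-benzylvanillin)
Product: 2 (4-benzyloxy-3-methoxyphenyl)methanol
Conditions: NaBH4 (0.5 equiv), MeOH/THF, 0 °C → rt
Reagents that add atoms: none
Why: Borohydride reduction of an aryl aldehyde to the benzylic alcohol; the aryl ethers are inert.

Step 2
Reactants: 2 (4-benzyloxy-3-methoxyphenyl)methanol
Product: 3 4-benzyloxy-3-methoxybenzyl bromide
Conditions: PBr3 (0.4 equiv), CH2Cl2, 0 °C; used freshly without storage
Reagents that add atoms: phosphorus tribromide, BrP(Br)Br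
Why: Bromination of a benzylic alcohol through its phosphite ester and bromide displacement; short contact at 0 °C should leave the aryl benzyl ether intact.

Step 3
Reactants: 4 propargyl alcohol; 3 4-benzyloxy-3-methoxybenzyl bromide
Product: 6 4-(4-benzyloxy-3-methoxyphenyl)but-2-yn-1-ol, via bis(bromomagnesium) propynolate 5 (not isolated)
Conditions: 4 (1.5 equiv), EtMgBr (2.9 equiv), THF, 0 °C → rt; CuCl (10 mol%); 3 (1.0 equiv), THF, 60 °C; aq NH4Cl
Reagents that add atoms: none
Why: Copper-catalysed coupling of an alkynylmagnesium halide with a benzylic bromide; the hydroxyl is masked as its unreactive magnesium alkoxide, so only the acetylide carbon should be benzylated.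

Step 4
Reactants: 7 3-benzyloxy-4-methoxybenzaldehyde (O-benzylisovanillin)
Product: 8 (3-benzyloxy-4-methoxyphenyl)methanol
Conditions: NaBH4 (0.5 equiv), MeOH/THF, 0 °C → rt
Reagents that add atoms: none
Why: Borohydride reduction of an aryl aldehyde, as in step 1.

Step 5
Reactants: 8 (3-benzyloxy-4-methoxyphenyl)methanol
Product: 9 3-benzyloxy-4-methoxybenzyl chloride
Conditions: SOCl2 (1.2 equiv), DMF (cat.), CH2Cl2, 0 °C → rt
Reagents that add atoms: thionyl chloride, O=S(Cl)Cl
Why: Chlorination of a benzylic alcohol through its chlorosulfite; the chloride is chosen over the bromide because it is less prone to homocoupling in step 6.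

Step 6
Reactants: 9 3-benzyloxy-4-methoxybenzyl chloride
Product: 10 (3-benzyloxy-4-methoxybenzyl)magnesium chloride (titrated THF solution, used directly)
Conditions: Mg turnings (3 equiv, activated with i-Bu2AlH, 1 mol%), THF, 0–5 °C, slow addition of 9 to about 0.3 M
Reagents that add atoms: magnesium, [Mg]
Why: Grignard formation by insertion of magnesium into the benzylic C–Cl bond; excess metal, low temperature, dilution and slow addition are the usual measures against Wurtz coupling.

Step 7
Reactants: 6 4-(4-benzyloxy-3-methoxyphenyl)but-2-yn-1-ol; 10 (3-benzyloxy-4-methoxybenzyl)magnesium chloride; 11 carbon dioxide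
Product: 15 3-(4-benzyloxy-3-methoxybenzyl)-4-(3-benzyloxy-4-methoxybenzyl)furan-2(5H)-one, via chloromagnesium alkynolate 12 (not isolated), via vinylmagnesium chelate 13 (not isolated), via Z-hydroxy acid 14 (not isolated)
Conditions: MeMgCl (1.0 equiv), THF, −20 °C; CuI (10 mol%), 10 (2.0 equiv), THF/toluene, −20 °C → rt; CO2 (1 atm), 0 °C → rt; 2 M HCl, rt
Reagents that add atoms: none
Why: MeMgCl converts the alcohol into alkoxide 12; the benzyl group of 10 passes to monovalent copper, and the alkoxide-bound organometallic adds across the triple bond so that the benzylic carbon bonds to the alkyne carbon next to CH2O (later C4) while the metal ends on the far carbon (later C3) anti to it, giving after transmetalation the five-membered oxamagnesacycle 13. CO2 then inserts into the vinyl C–Mg bond with retention of geometry, forming C2–C3. On acidification the Z-hydroxy acid 14, whose CO2H and CH2OH are cis, closes ring A by 5-exo-trig lactonisation (O1 onto C2). The closest known reaction type is the CuI-catalysed anti-carbomagnesiation of 2-alkyn-1-ols with Grignard reagents followed by CO2 capture to 2(5H)-furanones. No stereocentre is formed; the alkene geometry is fixed by the chelate. The step needs regioselectivity (isovanillyl-type benzyl on C4, carboxyl carbon on C3) and anti addition, and both are secured by the chelating alkoxide oxygen of the substrate, so the two near-identical arms cannot change places.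

Step 8
Reactants: 15 3-(4-benzyloxy-3-methoxybenzyl)-4-(3-benzyloxy-4-methoxybenzyl)furan-2(5H)-one
Product: 16 (3S,4R)-3-(4-benzyloxy-3-methoxybenzyl)-4-(3-benzyloxy-4-methoxybenzyl)dihydrofuran-2(3H)-one (cis)
Conditions: [Rh(nbd)2]BF4 (5 mol%), ZhaoPhos (5.5 mol%; the enantiomer that gives the (4R) lactone), H2 (60 bar), CH2Cl2/i-PrOH, 50 °C
Reagents that add atoms: none
Why: Rhodium-catalysed asymmetric hydrogenation of an α,β-unsaturated γ-lactone with cationic monovalent rhodium and a ferrocenyl bisphosphine–thiourea ligand, whose thiourea N–H groups should hydrogen-bond to the lactone carbonyl and hold C3=C4 on the metal; syn addition of H2 to the ligand-selected face sets C4 as R and gives the cis-lactone, with C3 formed as S and corrected in step 9.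

Step 9
Reactants: 16 (3S,4R)-cis-lactone
Product: 17 (3R,4R)-3-(4-benzyloxy-3-methoxybenzyl)-4-(3-benzyloxy-4-methoxybenzyl)dihydrofuran-2(3H)-one (trans)
Conditions: DBU (0.5 equiv), toluene, 90 °C
Reagents that add atoms: none
Why: Base-mediated epimerisation through the lactone enolate at C3, the only acidic stereocentre, should move the material to the thermodynamically preferred trans-3,4-disubstituted lactone; C4 is not enolisable and keeps its R configuration.

Step 10
Reactants: 17 (3R,4R)-trans-lactone bis(benzyl ether)
Product: 18 (3R,4R)-3-(4-hydroxy-3-methoxybenzyl)-4-(3-hydroxy-4-methoxybenzyl)dihydrofuran-2(3H)-one (target)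
Conditions: H2 (1 atm), 10% Pd/C, EtOAc/EtOH, rt
Reagents that add atoms: none
Why: Catalytic hydrogenolysis of the two aryl benzyl ethers; the lactone, the aryl methyl ethers and both stereocentres are not affected under these neutral conditions.

**Compound list**

1 | 4-benzyloxy-3-methoxybenzaldehyde (O-benzylvanillin) | COc1cc(C=O)ccc1OCc1ccccc1 | starting material
2 | (4-benzyloxy-3-methoxyphenyl)methanol | COc1cc(CO)ccc1OCc1ccccc1 | intermediate
3 | 4-benzyloxy-3-methoxybenzyl bromide | COc1cc(CBr)ccc1OCc1ccccc1 | intermediate
4 | propargyl alcohol | C#CCO | starting material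
5 | bromomagnesium 3-(bromomagnesio)prop-2-yn-1-olate | Br[Mg]OCC#C[Mg]Br | intermediate
6 | 4-(4-benzyloxy-3-methoxyphenyl)but-2-yn-1-ol | OCC#CCc1ccc(OCc2ccccc2)c(OC)c1 | intermediate
7 | 3-benzyloxy-4-methoxybenzaldehyde (O-benzylisovanillin) | COc1ccc(C=O)cc1OCc1ccccc1 | starting material
8 | (3-benzyloxy-4-methoxyphenyl)methanol | COc1ccc(CO)cc1OCc1ccccc1 | intermediate
9 | 3-benzyloxy-4-methoxybenzyl chloride | COc1ccc(CCl)cc1OCc1ccccc1 | intermediate
10 | (3-benzyloxy-4-methoxybenzyl)magnesium chloride | COc1ccc(C[Mg]Cl)cc1OCc1ccccc1 | intermediate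
11 | carbon dioxide | O=C=O | starting material
12 | chloromagnesium 4-(4-benzyloxy-3-methoxyphenyl)but-2-yn-1-olate | Cl[Mg]OCC#CCc1ccc(OCc2ccccc2)c(OC)c1 | intermediate
13 | 3-(4-benzyloxy-3-methoxybenzyl)-4-(3-benzyloxy-4-methoxybenzyl)-2,5-dihydro-1,2-oxamagnesole | COc1ccc(CC2=C(Cc3ccc(OCc4ccccc4)c(OC)c3)[Mg]OC2)cc1OCc1ccccc1 | intermediate
14 | (Z)-2-(4-benzyloxy-3-methoxybenzyl)-3-(3-benzyloxy-4-methoxybenzyl)-4-hydroxybut-2-enoic acid | OC/C(Cc1ccc(OC)c(OCc2ccccc2)c1)=C(/Cc1ccc(OCc2ccccc2)c(OC)c1)C(=O)O | intermediate
15 | 3-(4-benzyloxy-3-methoxybenzyl)-4-(3-benzyloxy-4-methoxybenzyl)furan-2(5H)-one | COc1ccc(CC2=C(Cc3ccc(OCc4ccccc4)c(OC)c3)C(=O)OC2)cc1OCc1ccccc1 | intermediate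
16 | (3S,4R)-3-(4-benzyloxy-3-methoxybenzyl)-4-(3-benzyloxy-4-methoxybenzyl)dihydrofuran-2(3H)-one | COc1ccc(C[C@H]2COC(=O)[C@H]2Cc2ccc(OCc3ccccc3)c(OC)c2)cc1OCc1ccccc1 | intermediate
17 | (3R,4R)-3-(4-benzyloxy-3-methoxybenzyl)-4-(3-benzyloxy-4-methoxybenzyl)dihydrofuran-2(3H)-one | COc1ccc(C[C@H]2COC(=O)[C@@H]2Cc2ccc(OCc3ccccc3)c(OC)c2)cc1OCc1ccccc1 | intermediate
18 | (3R,4R)-3-(4-hydroxy-3-methoxybenzyl)-4-(3-hydroxy-4-methoxybenzyl)dihydrofuran-2(3H)-one | COc1ccc(C[C@H]2COC(=O)[C@@H]2Cc2ccc(O)c(OC)c2)cc1O | target

**Step count**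

Total steps: 10. Longest linear sequence: 7 steps (steps 1, 2, 3, 7, 8, 9, 10; the branch through steps 4, 5, 6 is equally long).

**Steps most likely to fail**

Step 8. Hydrogen uptake at the tetrasubstituted C3=C4 bond may be slow or incomplete, and the catalyst may discriminate poorly between the two faces. The fallback sets out from 15 and comes back at 18. Hydrogenation over a heterogeneous catalyst (H2 10 bar, 10% Pd/C, EtOAc/AcOH, 50 °C) should add H2 syn from either face and cleave both benzyl ethers in the same operation, giving racemic cis-3-(4-hydroxy-3-methoxybenzyl)-4-(3-hydroxy-4-methoxybenzyl)dihydrofuran-2(3H)-one F1. DBU (3 equiv, THF, 60 °C; then dilute HCl) should epimerise C3 to the racemic trans-lactone F2. Preparative chromatography on a chiral stationary phase (amylose tris(3,5-dimethylphenylcarbamate), supercritical CO2/MeOH) then separates the antipodes and delivers 18, assigned as in the assumption.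

Step 7. Deprotonation at the benzylic–propargylic CH2 of 12 may lead to allene isomerisation instead of carbometalation, addition of the bulky benzylic reagent may stall, or 13 may be protonated before CO2 capture. The fallback sets out from 1 and 9 and comes back at 15, placing the two arms by construction in another way.
- Aldehyde 1, tetronic acid (furan-2,4(3H,5H)-dione) and Hantzsch ester with L-proline (cat.) in CH2Cl2 should give, by Knoevenagel condensation and transfer hydrogenation, 3-(4-benzyloxy-3-methoxybenzyl)-4-hydroxyfuran-2(5H)-one F3.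
- Tf2O and i-Pr2NEt in CH2Cl2 at −78 °C convert this into 4-(4-benzyloxy-3-methoxybenzyl)-5-oxo-2,5-dihydrofuran-3-yl trifluoromethanesulfonate F4.
- Chloride 9 with zinc dust and LiCl in THF at rt gives (3-benzyloxy-4-methoxybenzyl)zinc chloride F5; zinc insertion is far less prone to homocoupling than magnesium insertion.
- Negishi coupling of the triflate with the zinc reagent (Pd(PPh3)4, zerovalent palladium, THF, 50 °C) forms the C4–CH2 bond and gives 15.

Step 6. Wurtz-type homocoupling of the electron-rich benzylic chloride with freshly formed Grignard reagent at the metal surface may consume the halide. The fallback sets out from 9 and comes back at 10; it makes the benzylic metal by exchange, so that halide and organometallic never coexist.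
- Chloride 9 with benzeneselenol and K2CO3 in DMF at rt gives 3-benzyloxy-4-methoxybenzyl phenyl selenide F6.
- Selenium–lithium exchange with n-BuLi in THF at −78 °C gives (3-benzyloxy-4-methoxybenzyl)lithium F7.
- Transmetalation with anhydrous MgCl2 in THF (−78 °C → 0 °C) gives the solution of 10 for step 7.

**Further compounds**

F1 | step 8 | racemic cis-3-(4-hydroxy-3-methoxybenzyl)-4-(3-hydroxy-4-methoxybenzyl)dihydrofuran-2(3H)-one | COc1ccc(C[C@H]2COC(=O)[C@H]2Cc2ccc(O)c(OC)c2)cc1O.COc1ccc(C[C@@H]2COC(=O)[C@@H]2Cc2ccc(O)c(OC)c2)cc1O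
F2 | step 8 | racemic trans-3-(4-hydroxy-3-methoxybenzyl)-4-(3-hydroxy-4-methoxybenzyl)dihydrofuran-2(3H)-one | COc1ccc(C[C@H]2COC(=O)[C@@H]2Cc2ccc(O)c(OC)c2)cc1O.COc1ccc(C[C@@H]2COC(=O)[C@H]2Cc2ccc(O)c(OC)c2)cc1O
F3 | step 7 | 3-(4-benzyloxy-3-methoxybenzyl)-4-hydroxyfuran-2(5H)-one | COc1cc(CC2=C(O)COC2=O)ccc1OCc1ccccc1
F4 | step 7 | 4-(4-benzyloxy-3-methoxybenzyl)-5-oxo-2,5-dihydrofuran-3-yl trifluoromethanesulfonate | COc1cc(CC2=C(OS(=O)(=O)C(F)(F)F)COC2=O)ccc1OCc1ccccc1
F5 | step 7 | (3-benzyloxy-4-methoxybenzyl)zinc chloride | COc1ccc(C[Zn]Cl)cc1OCc1ccccc1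
F6 | step 6 | 3-benzyloxy-4-methoxybenzyl phenyl selenide | COc1ccc(C[Se]c2ccccc2)cc1OCc1ccccc1
F7 | step 6 | (3-benzyloxy-4-methoxybenzyl)lithium | [Li]Cc1ccc(OC)c(OCc2ccccc2)c1
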